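## Retrosynthetic overview

- Isochroman numbering is used for each half (C1, O2, C3, C4, C4a, C5–C8, C8a; bridge CH2 = C9 on C7/C7'). The feature the route rests on: the quinone methide half is the isochroman half minus the hydrogen on C1 and the one on O8, so the target is one dehydrogenation away from a C2-symmetric bis-isochroman (20).
- 20 ⇒ open-chain bis(resorcinol) diol 17 + 2 CH2(OMe)2 by a twofold oxa-Pictet–Spengler closure (C1–O2 and C1–C8a in both halves). Both pyran rings form in this one step, and in 17 C8a is the only ring carbon still bearing hydrogen (C5 carries CH3, C7 the C9 bridge).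
- 17 ⇒ tetramethyl ether diol 13 by Mitsunobu inversion at both carbinol carbons (future C3/C3') and O-demethylation. 13 ⇒ two molecules of aryl alcohol 8 + ethyl formate (C9) by lithiation between the two methoxy groups, then ionic deoxygenation.
- 8 ⇒ aryl bromide 5 + C2-symmetric (2S,3S)-2,3-epoxybutane (sets C4 by SN2 inversion). 5 ⇒ 1-bromo-3,5-dimethoxybenzene by formylation and reduction (C5 methyl).

Key step: step 9

Assumptions:
- The target is drawn as its 8-oxo/6-hydroxy tautomer; the 6-oxo/8-hydroxy form is the same compound by proton shift.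
- (2S,3S)-2,3-Epoxybutane is taken as a purchasable enantiopure reagent; otherwise it is two steps from (2R,3R)-butane-2,3-diol.

## Route

Step 1
Reactants: 1 1-bromo-3,5-dimethoxybenzene; 2 N,N-dimethylformamide
Product: 4 2-bromo-4,6-dimethoxybenzaldehyde, via aryl iminium chloride 3 (not isolated)
Conditions: POCl3, DMF, 0 °C → 90 °C; then aq. NaOAc
Reagents that add atoms: N,N-dimethylformamide (CN(C)C=O); water (O)
Why: Vilsmeier–Haack formylation should go to the ring carbon para to one methoxy group and ortho to the other (next to bromine), the position between the two methoxy groups being the more hindered, and aqueous work-up hydrolyses iminium salt 3 to the aldehyde.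

Step 2
Reactants: 4 2-bromo-4,6-dimethoxybenzaldehyde
Product: 5 1-bromo-3,5-dimethoxy-2-methylbenzene
Conditions: Et3SiH (4 equiv), TFA, CH2Cl2, 0 °C → rt
Reagents that add atoms: none
Why: Ionic hydrogenation reduces an aldehyde on an ortho,para-dimethoxy ring to the methyl group by two hydride transfers to oxygen-stabilised benzylic cations and leaves the aryl bromide intact, which catalytic hydrogenation would not.

Step 3
Reactants: 5 1-bromo-3,5-dimethoxy-2-methylbenzene; 6 (2S,3S)-2,3-epoxybutane
Product: 8 (2S,3S)-3-(3,5-dimethoxy-2-methylphenyl)butan-2-ol, via aryllithium 7 (not isolated)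
Conditions: n-BuLi (1.05 equiv), THF, −78 °C; then 6 (1.3 equiv), BF3·OEt2 (1.3 equiv), −78 °C; aq. NaHCO3
Reagents that add atoms: (2S,3S)-2,3-epoxybutane (C[C@@H]1O[C@H]1C)
Why: Bromine–lithium exchange followed by BF3-promoted SN2 opening of the epoxide; the two epoxide carbons are equivalent by the C2 axis, so a single erythro alcohol should form, with inversion at the attacked carbon setting the benzylic centre (future C4) as S and the carbinol carbon staying S.

Step 4
Reactants: 8 (2S,3S)-3-(3,5-dimethoxy-2-methylphenyl)butan-2-ol (2 equiv); 9 ethyl formate (1 equiv)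
Product: 12 bis{4-[(2S,3S)-3-hydroxybutan-2-yl]-2,6-dimethoxy-3-methylphenyl}methanol, via dilithio aryl alkoxide 10 (not isolated), via lithium alkoxide aldehyde 11 (not isolated)
Conditions: n-BuLi (2.2 equiv per 8), TMEDA, THF, 0 °C → rt; then HCO2Et (0.5 equiv per 8), −78 °C → rt; aq. NH4Cl
Reagents that add atoms: ethyl formate (CCOC=O)
Why: Directed ortho-metalation: after the alkoxide has formed, the second equivalent of base removes the ring proton flanked by both methoxy groups (future C7), and two such aryllithiums add in turn to ethyl formate through aldehyde 11 to give the symmetric diarylmethanol without touching the stereocentres.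

Step 5
Reactants: 12 bis{4-[(2S,3S)-3-hydroxybutan-2-yl]-2,6-dimethoxy-3-methylphenyl}methanol
Product: 13 bis{4-[(2S,3S)-3-hydroxybutan-2-yl]-2,6-dimethoxy-3-methylphenyl}methane
Conditions: Et3SiH (4 equiv), TFA (10 equiv), CH2Cl2, 0 °C; then K2CO3, MeOH, rt (removes any trifluoroacetate)
Reagents that add atoms: none
Why: Ionic deoxygenation: TFA ionises only the diaryl carbinol, whose cation is stabilised by four ortho-methoxy groups, and triethylsilane reduces it to the C9 methylene, while the secondary alcohols do not ionise under these conditions.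

Step 6
Reactants: 13 bis{4-[(2S,3S)-3-hydroxybutan-2-yl]-2,6-dimethoxy-3-methylphenyl}methane; 14 4-nitrobenzoic acid
Product: 15 bis{2,6-dimethoxy-3-methyl-4-[(2S,3R)-3-(4-nitrobenzoyloxy)butan-2-yl]phenyl}methane
Conditions: 4-nitrobenzoic acid (3 equiv), PPh3 (3 equiv), DIAD (3 equiv), THF, 0 °C → rt
Reagents that add atoms: 4-nitrobenzoic acid (OC(=O)c1ccc(cc1)[N+](=O)[O-])
Why: Mitsunobu reaction in its variant for hindered secondary alcohols: the carboxylate displaces the activated oxygen by SN2, which inverts both carbinol carbons from S to R and gives the threo arrangement needed for the trans-3,4-dimethyl pattern, the benzylic centres taking no part.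

Step 7
Reactants: 15 bis{2,6-dimethoxy-3-methyl-4-[(2S,3R)-3-(4-nitrobenzoyloxy)butan-2-yl]phenyl}methane
Product: 16 bis{2,6-dihydroxy-3-methyl-4-[(2S,3R)-3-(4-nitrobenzoyloxy)butan-2-yl]phenyl}methane
Conditions: BBr3 (10 equiv), CH2Cl2, −78 °C → 0 °C; then ice-water
Reagents that add atoms: none
Why: Lewis acid demethylation of the four aryl methyl ethers with BBr3, during which the electron-poor benzoates keep the secondary oxygens from being converted into bromides.

Step 8
Reactants: 16 bis{2,6-dihydroxy-3-methyl-4-[(2S,3R)-3-(4-nitrobenzoyloxy)butan-2-yl]phenyl}methane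
Product: 17 bis{2,6-dihydroxy-4-[(2S,3R)-3-hydroxybutan-2-yl]-3-methylphenyl}methane
Conditions: K2CO3 (6 equiv), MeOH, rt, Ar; then 1 M HCl
Reagents that add atoms: none
Why: Base-mediated methanolysis (transesterification) of the activated 4-nitrobenzoates cleaves only the acyl C–O bond, so both secondary alcohols are released with retention.

Step 9
Reactants: 17 bis{2,6-dihydroxy-4-[(2S,3R)-3-hydroxybutan-2-yl]-3-methylphenyl}methane; 18 dimethoxymethane
Product: 20 bis[(3R,4S)-6,8-dihydroxy-3,4,5-trimethylisochroman-7-yl]methane, via bis(methoxymethyl) ether 19 (not isolated)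
Conditions: CH2(OMe)2 (2.4 equiv), TsOH·H2O (20 mol %), MeCN (0.02 M), 45 °C, Ar; then 0.5 M HCl in MeOH, rt (cleaves any phenol O-formals)
Reagents that add atoms: dimethoxymethane (COCOC)
Why: Acid-catalysed acetal exchange turns each secondary alcohol into its methoxymethyl ether (19), loss of methanol gives the oxocarbenium ion O2=C1H2(+), and C8a of the same ring (ortho to O8–H, para to O6–H) attacks it and rearomatises, forming C1–O2 and C1–C8a in each half. This is the oxa-Pictet–Spengler cyclisation of 2-arylethanols with a formaldehyde acetal, run twice on one C2-symmetric substrate. Each of the two pyran rings closes by 6-endo-trig attack of the arene on the tethered oxocarbenium ion. No stereocentre is created, since C1 is a CH2 group, and C3 and C4 are not ionised under these conditions and keep their (3R,4S) configuration. The selectivity required is regiochemical and intra- versus intermolecular: C8a is the only ring carbon that still carries hydrogen (C5 has the methyl group, C7 the C9 bridge), and the tether should make ring closure faster than bridging between molecules, which dilution and a near-stoichiometric amount of acetal support. A hydroxymethylation at C8a that precedes O-closure would lead through the ortho-quinone methide to the same isochroman, so both orders of bond formation converge on 20.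

Step 10
Reactants: 20 bis[(3R,4S)-6,8-dihydroxy-3,4,5-trimethylisochroman-7-yl]methane
Product: 21 (3R,4S)-7-{[(3R,4S)-6,8-dihydroxy-3,4,5-trimethylisochroman-7-yl]methyl}-6-hydroxy-3,4,5-trimethyl-3,4-dihydro-8H-isochromen-8-one (Dicitrinone I)
Conditions: DDQ (0.9 equiv), 1,4-dioxane, 10 °C → rt, Ar
Reagents that add atoms: none
Why: DDQ dehydrogenation of a 6,8-dihydroxyisochroman to its quinone methide: hydride should leave from C1, the C–H that is benzylic, alpha to O2 and ortho/para to the O8/O6 hydroxyls, and loss of the O8 proton gives the C1=C8a/C8=O system; the two rings are equivalent by C2 symmetry, so either gives 21, and slightly less than one equivalent limits double oxidation.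

## Compound list

1 | 1-bromo-3,5-dimethoxybenzene | COc1cc(Br)cc(OC)c1 | starting material
2 | N,N-dimethylformamide | CN(C)C=O | starting material
3 | [(2-bromo-4,6-dimethoxyphenyl)methylidene]dimethyliminium chloride | C[N+](C)=Cc1c(Br)cc(OC)cc1OC.[Cl-] | intermediate
4 | 2-bromo-4,6-dimethoxybenzaldehyde | O=Cc1c(Br)cc(OC)cc1OC | intermediate
5 | 1-bromo-3,5-dimethoxy-2-methylbenzene | Cc1c(Br)cc(OC)cc1OC | intermediate
6 | (2S,3S)-2,3-epoxybutane | C[C@@H]1O[C@H]1C | starting material
7 | (3,5-dimethoxy-2-methylphenyl)lithium | [Li]c1cc(OC)cc(OC)c1C | intermediate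
8 | (2S,3S)-3-(3,5-dimethoxy-2-methylphenyl)butan-2-ol | Cc1c(OC)cc(OC)cc1[C@H](C)[C@H](C)O | intermediate
9 | ethyl formate | CCOC=O | starting material
10 | lithium (2S,3S)-3-(4-lithio-3,5-dimethoxy-2-methylphenyl)butan-2-olate | Cc1c(OC)c([Li])c(OC)cc1[C@H](C)[C@H](C)O[Li] | intermediate
11 | lithium (2S,3S)-3-(4-formyl-3,5-dimethoxy-2-methylphenyl)butan-2-olate | Cc1c(OC)c(C=O)c(OC)cc1[C@H](C)[C@H](C)O[Li] | intermediate
12 | bis{4-[(2S,3S)-3-hydroxybutan-2-yl]-2,6-dimethoxy-3-methylphenyl}methanol | OC(c1c(OC)cc([C@H](C)[C@H](C)O)c(C)c1OC)c1c(OC)cc([C@H](C)[C@H](C)O)c(C)c1OC | intermediate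
13 | bis{4-[(2S,3S)-3-hydroxybutan-2-yl]-2,6-dimethoxy-3-methylphenyl}methane | C(c1c(OC)cc([C@H](C)[C@H](C)O)c(C)c1OC)c1c(OC)cc([C@H](C)[C@H](C)O)c(C)c1OC | intermediate
14 | 4-nitrobenzoic acid | OC(=O)c1ccc(cc1)[N+](=O)[O-] | starting material
15 | bis{2,6-dimethoxy-3-methyl-4-[(2S,3R)-3-(4-nitrobenzoyloxy)butan-2-yl]phenyl}methane | C(c1c(OC)cc([C@H](C)[C@@H](C)OC(=O)c2ccc(cc2)[N+](=O)[O-])c(C)c1OC)c1c(OC)cc([C@H](C)[C@@H](C)OC(=O)c2ccc(cc2)[N+](=O)[O-])c(C)c1OC | intermediate
16 | bis{2,6-dihydroxy-3-methyl-4-[(2S,3R)-3-(4-nitrobenzoyloxy)butan-2-yl]phenyl}methane | C(c1c(O)cc([C@H](C)[C@@H](C)OC(=O)c2ccc(cc2)[N+](=O)[O-])c(C)c1O)c1c(O)cc([C@H](C)[C@@H](C)OC(=O)c2ccc(cc2)[N+](=O)[O-])c(C)c1O | intermediate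
17 | bis{2,6-dihydroxy-4-[(2S,3R)-3-hydroxybutan-2-yl]-3-methylphenyl}methane | C(c1c(O)c(C)c([C@H](C)[C@@H](C)O)cc1O)c1c(O)c(C)c([C@H](C)[C@@H](C)O)cc1O | intermediate
18 | dimethoxymethane | COCOC | starting material
19 | bis{2,6-dihydroxy-4-[(2S,3R)-3-(methoxymethoxy)butan-2-yl]-3-methylphenyl}methane | C(c1c(O)c(C)c([C@H](C)[C@@H](C)OCOC)cc1O)c1c(O)c(C)c([C@H](C)[C@@H](C)OCOC)cc1O | intermediate
20 | bis[(3R,4S)-6,8-dihydroxy-3,4,5-trimethylisochroman-7-yl]methane | C(c1c(O)c(C)c2c(c1O)CO[C@H](C)[C@H]2C)c1c(O)c(C)c2c(c1O)CO[C@H](C)[C@H]2C | intermediate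
21 | (3R,4S)-7-{[(3R,4S)-6,8-dihydroxy-3,4,5-trimethylisochroman-7-yl]methyl}-6-hydroxy-3,4,5-trimethyl-3,4-dihydro-8H-isochromen-8-one (Dicitrinone I) | CC1=C2C(=CO[C@H](C)[C@H]2C)C(=O)C(Cc2c(O)c(C)c3c(c2O)CO[C@H](C)[C@H]3C)=C1O | target

## Step count and risks

Total step count: 10. Longest linear sequence: 10 steps (from compound 1).

Steps most likely to fail:

1. Step 10. The second, equally reactive ring may be oxidised as well, hydride may be lost from the doubly benzylic C9 bridge instead of C1, or the electrophilic quinone methide may add nucleophiles during isolation. The fallback avoids any oxidant and sets out from 17. One equivalent of dimethoxymethane under the conditions of step 9 should close one ring only and give the mono-isochroman F1, with unreacted 17 and doubly closed 20 recovered and reused. The second ring is then closed at the formic acid oxidation level with triethyl orthoformate and acid: formylation at the free C8a and cyclisation give the 1-ethoxyisochroman F2, which should lose ethanol to the quinone methide. This returns to the route at 21.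

2. Step 9. The electrophile may bridge two molecules through hydroxymethyl intermediates, tie two phenol oxygens together as a formal, or attack C7 ipso and split the C9 bridge. The fallback sets out from 17 and brings in C1 as a formyl group, which deactivates each ring as soon as it has reacted. Excess triethyl orthoformate with acid should formylate both C8a positions and close both rings to the bis(quinone methide) F3. Sodium borohydride then delivers hydride to C1 of each quinone methide and returns to the route at 20.

3. Step 6. Elimination to the styrene-type alkene, incomplete double inversion, or partial retention through aryl participation may occur at the hindered carbinol carbons. The fallback sets out from 13 and inverts by redox instead of substitution. Dess–Martin oxidation gives the diketone F4. L-Selectride at −78 °C should then reduce under Felkin–Anh control, hydride attacking anti to the aryl group, to the threo diol F5. Acylation with 4-nitrobenzoyl chloride and pyridine returns to the route at 15.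

Further compounds
F1 | step 10 | (2R,3S)-3-[4-{[(3R,4S)-6,8-dihydroxy-3,4,5-trimethylisochroman-7-yl]methyl}-3,5-dihydroxy-2-methylphenyl]butan-2-ol | C(c1c(O)c(C)c2c(c1O)CO[C@H](C)[C@H]2C)c1c(O)c(C)c([C@H](C)[C@@H](C)O)cc1O
F2 | step 10 | (3R,4S)-1-ethoxy-7-{[(3R,4S)-6,8-dihydroxy-3,4,5-trimethylisochroman-7-yl]methyl}-3,4,5-trimethylisochroman-6,8-diol (C1 epimers) | C(c1c(O)c(C)c2c(c1O)C(OCC)O[C@H](C)[C@H]2C)c1c(O)c(C)c2c(c1O)CO[C@H](C)[C@H]2C
F3 | step 9 | 7,7'-methylenebis[(3R,4S)-6-hydroxy-3,4,5-trimethyl-3,4-dihydro-8H-isochromen-8-one] | C(C1=C(O)C(C)=C2C(=CO[C@H](C)[C@H]2C)C1=O)C1=C(O)C(C)=C2C(=CO[C@H](C)[C@H]2C)C1=O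
F4 | step 6 | bis{2,6-dimethoxy-3-methyl-4-[(2S)-3-oxobutan-2-yl]phenyl}methane | C(c1c(OC)cc([C@H](C)C(C)=O)c(C)c1OC)c1c(OC)cc([C@H](C)C(C)=O)c(C)c1OC
F5 | step 6 | bis{4-[(2S,3R)-3-hydroxybutan-2-yl]-2,6-dimethoxy-3-methylphenyl}methane | C(c1c(OC)cc([C@H](C)[C@@H](C)O)c(C)c1OC)c1c(OC)cc([C@H](C)[C@@H](C)O)c(C)c1OC
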